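**Retrosynthetic overview**

1. The target is disconnected (step 16) to octalin ketal 20: one bromonium-triggered 1,2-shift contracts a six-membered ring to the cyclopentane (ring B), sets the C–Br bond and the quaternary carbon of ring C, and closes the lactone (ring D).
2. Enabling feature: in 20 the ketal carbon C1 of the six-membered ring (C1–C4, C4a, C8a) is bonded to alkene carbon C8a of the C8=C8a bond, which C8a shares with ring C. Br+ at C8 makes C8a electron-poor, ring bond C1–C2 shifts to C8a, and the C5 hydroxyl (1,3 to C8a, same face) captures the resulting dioxolanylium carbon.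
3. 20 comes from enone 19, made by aldol condensation (closes ring C); carbinol C5 comes from two Grignard additions to the bridged lactone 14; the six-membered precursor of ring B comes from quinidine-desymmetrised tetrahydrophthalic anhydride 8 through an iodolactone.
4. Ring A is attached by SmI2 Barbier coupling of iodide 13 with (R)-bromoketone 7, itself made from sulcatone 1 by an enantiospecific bromonium cyclisation.
5. Order of ring formation: ring A (step 4); temporary bridged lactone (step 6, opened in step 11); ring C (step 14); temporary dioxolane (step 15); ring B by contraction together with ring D (step 16).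

Key step: step 16

Numbering: bicyclic intermediates are numbered as octalins (C1–C8a); C1 becomes the lactone carbonyl, C2–C4 with C4a and C8a the cyclopentane, C5 the lactone C(CH3)–O carbon, C8 the CHBr carbon.
Assumption: quinidine is taken to give the (1R,6S) hemiester and the L-fructose-derived Shi ketone the (S)-epoxide; if either sense is the opposite, quinine or the D-fructose-derived ketone is used instead.

Step 1
Reactants: 1 6-methylhept-5-en-2-one (sulcatone)
Product: 2 4-[(2S)-3,3-dimethyloxiran-2-yl]butan-2-one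
Conditions: L-fructose-derived Shi ketone (0.3 equiv), KHSO5 (as Oxone), K2CO3, Bu4NHSO4, MeCN/CH2(OMe)2/aq. buffer pH 10.5, 0 °C
Reagents that add atoms: potassium peroxymonosulfate [K+].[O-]S(=O)(=O)OO
Why: Shi asymmetric epoxidation, in which the dioxirane of the chiral ketone attacks the trisubstituted alkene through a spiro transition state and the catalyst enantiomer is chosen so that the CH epoxide carbon is S.

Step 2
Reactants: 2 4-[(2S)-3,3-dimethyloxiran-2-yl]butan-2-one
Product: 4 4-[(2S)-3,3-dimethyloxiran-2-yl]but-1-en-2-yl acetate, via lithium enolate 3 (not isolated)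
Conditions: LiN(i-Pr)2, THF, −78 °C; Ac2O, −78 °C
Reagents that add atoms: acetic anhydride CC(=O)OC(C)=O
Why: kinetic deprotonation at the methyl group and O-acetylation of the enolate (enol ester formation) should give the terminal enol acetate, the epoxide and its stereocenter being inert to the hindered base at −78 °C.

Step 3
Reactants: 4 4-[(2S)-3,3-dimethyloxiran-2-yl]but-1-en-2-yl acetate
Product: 5 (5R)-5-bromo-6-hydroxy-6-methylhept-1-en-2-yl acetate
Conditions: Li2NiBr4, THF, 0 °C
Reagents that add atoms: dilithium tetrabromonickelate [Li+].[Li+].[Ni+2].[Br-].[Br-].[Br-].[Br-]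
Why: SN2 opening of the epoxide by bromide at the less substituted carbon (halohydrin formation) proceeds with inversion and turns the (S)-epoxide into the (R)-bromide next to a tertiary alcohol.

Step 4
Reactants: 5 (5R)-5-bromo-6-hydroxy-6-methylhept-1-en-2-yl acetate
Product: 7 (4R)-4-bromo-3,3-dimethylcyclohexan-1-one, via tertiary trifluoroacetate 6 (not isolated)
Conditions: (CF3CO)2O, 2,6-lutidine, CH2Cl2, −20 °C; then (CF3)2CHOH, 0.01 M, 0 °C to rt
Reagents that add atoms: none
Why: solvolysis of the tertiary ester with neighbouring-group participation of bromine should give a configurationally defined bromonium ion that the enol acetate CH2 opens at the tertiary carbon (6-endo bromonium-initiated cation–olefin cyclisation), so the CHBr carbon keeps its configuration and loss of the acetyl group leaves the ketone.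

Step 5
Reactants: 8 cis-1,2,3,6-tetrahydrophthalic anhydride
Product: 9 (1R,6S)-6-[(benzyloxy)carbonyl]cyclohex-3-ene-1-carboxylic acid
Conditions: BnOH, quinidine (1.1 equiv), toluene, −55 °C
Reagents that add atoms: benzyl alcohol OCc1ccccc1
Why: cinchona-alkaloid-mediated desymmetrising alcoholysis of a meso anhydride, in which the alkaloid selects one enantiotopic carbonyl group and so fixes both cis ring stereocenters (future C4 and C4a).

Step 6
Reactants: 9 (1R,6S)-6-[(benzyloxy)carbonyl]cyclohex-3-ene-1-carboxylic acid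
Product: 10 benzyl (1R,2S,4S,5S)-4-iodo-7-oxo-6-oxabicyclo[3.2.1]octane-2-carboxylate
Conditions: I2, KI, NaHCO3, H2O/CH2Cl2, 0 °C to rt, dark
Reagents that add atoms: iodine II
Why: iodolactonisation, in which the carboxylate adds anti to the iodonium ion at the alkene carbon 1,3 to it (γ-lactone) and thereby places oxygen on the future C1, cis to the carboxyl carbon.

Step 7
Reactants: 10 benzyl (1R,2S,4S,5S)-4-iodo-7-oxo-6-oxabicyclo[3.2.1]octane-2-carboxylate
Product: 11 (1R,2S,5R)-7-oxo-6-oxabicyclo[3.2.1]octane-2-carboxylic acid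
Conditions: H2 (1 atm), 10% Pd/C, Et3N, EtOAc, rt
Reagents that add atoms: none
Why: hydrogenolysis should cleave the benzyl ester and the C–I bond in one operation without touching a stereocenter that is kept.

Step 8
Reactants: 11 (1R,2S,5R)-7-oxo-6-oxabicyclo[3.2.1]octane-2-carboxylic acid
Product: 12 (1R,2S,5R)-2-(hydroxymethyl)-6-oxabicyclo[3.2.1]octan-7-one
Conditions: BH3·SMe2, THF, 0 °C to rt; MeOH
Reagents that add atoms: none
Why: borane reduces a carboxylic acid much faster than a lactone (chemoselective acid reduction), so only the side-chain carboxyl becomes CH2OH.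

Step 9
Reactants: 12 (1R,2S,5R)-2-(hydroxymethyl)-6-oxabicyclo[3.2.1]octan-7-one
Product: 13 (1R,2S,5R)-2-(iodomethyl)-6-oxabicyclo[3.2.1]octan-7-one
Conditions: PPh3, I2, imidazole, CH2Cl2, 0 °C to rt
Reagents that add atoms: iodine II
Why: Appel-type iodination of the primary alcohol through the alkoxyphosphonium ion (SN2 at CH2), which no stereocenter takes part in.

Step 10
Reactants: 13 (1R,2S,5R)-2-(iodomethyl)-6-oxabicyclo[3.2.1]octan-7-one; 7 (4R)-4-bromo-3,3-dimethylcyclohexan-1-one
Product: 14 (1R,2R,5R)-2-{[(1R,4R)-4-bromo-1-hydroxy-3,3-dimethylcyclohexyl]methyl}-6-oxabicyclo[3.2.1]octan-7-one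
Conditions: SmI2 (2.5 equiv), NiI2 (2 mol %), THF, 0 °C
Reagents that add atoms: none
Why: SmI2 Barbier coupling, in which the alkylsamarium from the primary iodide should add to the ketone faster than SmI2 attacks the lactone or the hindered secondary bromide; it enters the Br-equatorial chair of 7 from the equatorial side because the axial path is blocked by the axial C3 methyl group, which makes the new hydroxyl axial and cis to bromine (carbinol carbon R), with the minor epimer removed by chromatography.

Step 11
Reactants: 14 (1R,2R,5R)-2-{[(1R,4R)-4-bromo-1-hydroxy-3,3-dimethylcyclohexyl]methyl}-6-oxabicyclo[3.2.1]octan-7-one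
Product: 15 1-[(1R,2R,5R)-2-{[(1R,4R)-4-bromo-1-hydroxy-3,3-dimethylcyclohexyl]methyl}-5-hydroxycyclohexyl]-3-(1,3-dioxolan-2-yl)propan-1-one (in equilibrium with its bridged lactol)
Conditions: [2-(1,3-dioxolan-2-yl)ethyl]MgBr (2.3 equiv), THF, −78 to −30 °C; aq. NH4Cl
Reagents that add atoms: [2-(1,3-dioxolan-2-yl)ethyl]magnesium bromide Br[Mg]CCC1OCCO1
Why: Grignard addition to the lactone should stop at the bridged magnesium lactolate (a stable tetrahedral intermediate), one further equivalent being consumed by the tertiary hydroxyl, so that work-up gives the hydroxy ketone with the C6–C8 chain in place.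

Step 12
Reactants: 15 1-[(1R,2R,5R)-2-{[(1R,4R)-4-bromo-1-hydroxy-3,3-dimethylcyclohexyl]methyl}-5-hydroxycyclohexyl]-3-(1,3-dioxolan-2-yl)propan-1-one
Product: 16 (2S)-2-[(1R,2R,5R)-2-{[(1R,4R)-4-bromo-1-hydroxy-3,3-dimethylcyclohexyl]methyl}-5-hydroxycyclohexyl]-4-(1,3-dioxolan-2-yl)butan-2-ol
Conditions: MeMgBr (5 equiv), THF/CH2Cl2, −78 to 0 °C
Reagents that add atoms: methylmagnesium bromide C[Mg]Br
Why: chelation-assisted Felkin–Anh Grignard addition, in which magnesium bridges the ketone and the C1 alkoxide so that the carbonyl oxygen lies on the C8a side and methyl enters anti to the branched ring carbon C4, which should give the (S)-carbinol whose hydroxyl is on the H-4a side as the lactone later requires.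

Step 13
Reactants: 16 (2S)-2-[(1R,2R,5R)-2-{[(1R,4R)-4-bromo-1-hydroxy-3,3-dimethylcyclohexyl]methyl}-5-hydroxycyclohexyl]-4-(1,3-dioxolan-2-yl)butan-2-ol
Product: 17 (3R,4R)-4-{[(1R,4R)-4-bromo-1-hydroxy-3,3-dimethylcyclohexyl]methyl}-3-[(2S)-4-(1,3-dioxolan-2-yl)-2-hydroxybutan-2-yl]cyclohexan-1-one
Conditions: Dess–Martin periodinane, pyridine, CH2Cl2, 0 °C to rt
Reagents that add atoms: none
Why: Dess–Martin oxidation converts the only secondary alcohol into the C1 ketone and leaves the two tertiary alcohols, the acetal and the bromide untouched.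

Step 14
Reactants: 17 (3R,4R)-4-{[(1R,4R)-4-bromo-1-hydroxy-3,3-dimethylcyclohexyl]methyl}-3-[(2S)-4-(1,3-dioxolan-2-yl)-2-hydroxybutan-2-yl]cyclohexan-1-one
Product: 19 (4R,4aS,5S)-4-{[(1R,4R)-4-bromo-1-hydroxy-3,3-dimethylcyclohexyl]methyl}-5-hydroxy-5-methyl-3,4,4a,5,6,7-hexahydronaphthalen-1(2H)-one, via hydroxy keto aldehyde 18 (not isolated)
Conditions: 1 M HCl, THF, rt; then neutralise, pyrrolidine (0.5 equiv), AcOH (0.5 equiv), MeOH, 40 °C
Reagents that add atoms: none
Why: acetal hydrolysis followed by amine-catalysed intramolecular aldol condensation, in which only C8a can reach the aldehyde in a six-membered ring (C2 would give an eight-membered ring and the bridged aldol cannot dehydrate), so ring C should close with the C8=C8a alkene conjugated to C1 and without epimerisable centers being touched.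

Step 15
Reactants: 19 (4R,4aS,5S)-4-{[(1R,4R)-4-bromo-1-hydroxy-3,3-dimethylcyclohexyl]methyl}-5-hydroxy-5-methyl-3,4,4a,5,6,7-hexahydronaphthalen-1(2H)-one
Product: 20 (4'R,4a'S,5'S)-4'-{[(1R,4R)-4-bromo-1-hydroxy-3,3-dimethylcyclohexyl]methyl}-5'-methyl-3',4',4a',5',6',7'-hexahydro-2'H-spiro[1,3-dioxolane-2,1'-naphthalen]-5'-ol
Conditions: TMSOCH2CH2OTMS, TMSOTf (5 mol %), CH2Cl2, −78 to −30 °C; pyridine; K2CO3/MeOH work-up
Reagents that add atoms: 1,2-bis(trimethylsilyloxy)ethane C[Si](C)(C)OCCO[Si](C)(C)C
Why: Noyori ketalisation converts a conjugated ketone into its dioxolane under aprotic conditions at low temperature without moving the double bond, and the C5 hydroxyl cannot reach C1 while C8a is trigonal.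

Step 16
Reactants: 20 (4'R,4a'S,5'S)-4'-{[(1R,4R)-4-bromo-1-hydroxy-3,3-dimethylcyclohexyl]methyl}-5'-methyl-3',4',4a',5',6',7'-hexahydro-2'H-spiro[1,3-dioxolane-2,1'-naphthalen]-5'-ol
Product: 23 target CNP0282702.1, via bromo dioxolanylium ion 21 (not isolated), via spiro ortho ester 22 (not isolated)
Conditions: N-bromosuccinimide (1.1 equiv), (CF3)2CHOH/CH2Cl2 1:4, −30 to 0 °C; then 1 M HCl, THF, rt
Reagents that add atoms: N-bromosuccinimide BrN1C(=O)CCC1=O; water O
Why: Proposed new method: N-bromosuccinimide, activated by hydrogen bonding to the fluorinated alcohol, forms the bromonium ion of the C8=C8a alkene on the face syn to H-4a; the ring bond C1–C2 lying anti to it shifts from C1 to C8a (six-membered ring to cyclopentane ring B) while the two ketal oxygens take up the charge as the 1,3-dioxolan-2-ylium ion 21, the C5 hydroxyl adds to that carbon to give ortho ester 22, and aqueous acid releases ethylene glycol and the lactone. The closest known reactions are the N-bromosuccinimide-induced semipinacol rearrangement of allylic alcohols, the 1,2-shift of α-halo ketals to esters and the ring-contracting Prins–pinacol rearrangement; new is the pairing of a bromonium trigger with an allylic ketal as migration origin, which delivers the acid oxidation level directly and leaves no hydrogen on C1 for a competing hydride shift. Ring B is not closed but contracted by a suprafacial 1,2-alkyl shift, and lactone ring D closes by 5-exo-trig addition of the tertiary hydroxyl to the dioxolanylium carbon, which the shift has placed 1,3-diaxial to it on ring C. The two new stereocenters (CHBr and the quaternary ring-fusion carbon) follow from stereospecific anti addition of Br and C2 across the alkene, so both are fixed relative to C4a by the face of bromination, while C4, C4a and C5 are carried over unchanged. The step needs bromination on the H-4a face and migration of C2 and not C4: the other face is shielded by the axial C4 side chain and the pseudoaxial C5 methyl group, only the bromonium ion on the H-4a face has an anti carbon–carbon bond whose shift ends in an oxygen-stabilised cation, and participation of a ketal oxygen from the wrong-face ion is reversible.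

**Compound list**

1 | 6-methylhept-5-en-2-one (sulcatone) | CC(=O)CCC=C(C)C | starting material
2 | 4-[(2S)-3,3-dimethyloxiran-2-yl]butan-2-one | CC(=O)CC[C@@H]1OC1(C)C | intermediate
3 | lithium 4-[(2S)-3,3-dimethyloxiran-2-yl]but-1-en-2-olate (not isolated) | [Li]OC(=C)CC[C@@H]1OC1(C)C | intermediate
4 | 4-[(2S)-3,3-dimethyloxiran-2-yl]but-1-en-2-yl acetate | CC(=O)OC(=C)CC[C@@H]1OC1(C)C | intermediate
5 | (5R)-5-bromo-6-hydroxy-6-methylhept-1-en-2-yl acetate | CC(=O)OC(=C)CC[C@@H](Br)C(C)(C)O | intermediate
6 | (5R)-5-bromo-6-methyl-6-(trifluoroacetoxy)hept-1-en-2-yl acetate (not isolated) | CC(=O)OC(=C)CC[C@@H](Br)C(C)(C)OC(=O)C(F)(F)F | intermediate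
7 | (4R)-4-bromo-3,3-dimethylcyclohexan-1-one | CC1(C)CC(=O)CC[C@H]1Br | intermediate
8 | cis-1,2,3,6-tetrahydrophthalic anhydride (meso) | O=C1OC(=O)[C@H]2CC=CC[C@@H]12 | starting material
9 | (1R,6S)-6-[(benzyloxy)carbonyl]cyclohex-3-ene-1-carboxylic acid | O=C(OCc1ccccc1)[C@H]1CC=CC[C@H]1C(=O)O | intermediate
10 | benzyl (1R,2S,4S,5S)-4-iodo-7-oxo-6-oxabicyclo[3.2.1]octane-2-carboxylate | O=C(OCc1ccccc1)[C@H]1C[C@H](I)[C@@H]2C[C@H]1C(=O)O2 | intermediate
11 | (1R,2S,5R)-7-oxo-6-oxabicyclo[3.2.1]octane-2-carboxylic acid | OC(=O)[C@H]1CC[C@@H]2C[C@H]1C(=O)O2 | intermediate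
12 | (1R,2S,5R)-2-(hydroxymethyl)-6-oxabicyclo[3.2.1]octan-7-one | OC[C@H]1CC[C@@H]2C[C@H]1C(=O)O2 | intermediate
13 | (1R,2S,5R)-2-(iodomethyl)-6-oxabicyclo[3.2.1]octan-7-one | IC[C@H]1CC[C@@H]2C[C@H]1C(=O)O2 | intermediate
14 | (1R,2R,5R)-2-{[(1R,4R)-4-bromo-1-hydroxy-3,3-dimethylcyclohexyl]methyl}-6-oxabicyclo[3.2.1]octan-7-one | CC1(C)C[C@](O)(C[C@H]2CC[C@@H]3C[C@H]2C(=O)O3)CC[C@H]1Br | intermediate
15 | 1-[(1R,2R,5R)-2-{[(1R,4R)-4-bromo-1-hydroxy-3,3-dimethylcyclohexyl]methyl}-5-hydroxycyclohexyl]-3-(1,3-dioxolan-2-yl)propan-1-one (open form of the bridged lactol) | CC1(C)C[C@](O)(C[C@H]2CC[C@@H](O)C[C@H]2C(=O)CCC3OCCO3)CC[C@H]1Br | intermediate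
16 | (2S)-2-[(1R,2R,5R)-2-{[(1R,4R)-4-bromo-1-hydroxy-3,3-dimethylcyclohexyl]methyl}-5-hydroxycyclohexyl]-4-(1,3-dioxolan-2-yl)butan-2-ol | CC1(C)C[C@](O)(C[C@H]2CC[C@@H](O)C[C@H]2[C@@](C)(O)CCC3OCCO3)CC[C@H]1Br | intermediate
17 | (3R,4R)-4-{[(1R,4R)-4-bromo-1-hydroxy-3,3-dimethylcyclohexyl]methyl}-3-[(2S)-4-(1,3-dioxolan-2-yl)-2-hydroxybutan-2-yl]cyclohexan-1-one | CC1(C)C[C@](O)(C[C@H]2CCC(=O)C[C@H]2[C@@](C)(O)CCC3OCCO3)CC[C@H]1Br | intermediate
18 | (4S)-4-[(1R,2R)-2-{[(1R,4R)-4-bromo-1-hydroxy-3,3-dimethylcyclohexyl]methyl}-5-oxocyclohexyl]-4-hydroxypentanal (not isolated) | CC1(C)C[C@](O)(C[C@H]2CCC(=O)C[C@H]2[C@@](C)(O)CCC=O)CC[C@H]1Br | intermediate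
19 | (4R,4aS,5S)-4-{[(1R,4R)-4-bromo-1-hydroxy-3,3-dimethylcyclohexyl]methyl}-5-hydroxy-5-methyl-3,4,4a,5,6,7-hexahydronaphthalen-1(2H)-one | CC1(C)C[C@](O)(C[C@H]2CCC(=O)C3=CCC[C@](C)(O)[C@@H]23)CC[C@H]1Br | intermediate
20 | (4'R,4a'S,5'S)-4'-{[(1R,4R)-4-bromo-1-hydroxy-3,3-dimethylcyclohexyl]methyl}-5'-methyl-3',4',4a',5',6',7'-hexahydro-2'H-spiro[1,3-dioxolane-2,1'-naphthalen]-5'-ol | CC1(C)C[C@](O)(C[C@H]2CCC3(OCCO3)C4=CCC[C@](C)(O)[C@@H]24)CC[C@H]1Br | intermediate
21 | ring-contracted bromo hydrindanyl 1,3-dioxolan-2-ylium ion, cis-fused, Br trans to the migrated CH2 (not isolated) | CC1(C)C[C@](O)(C[C@H]2CC[C@@]3(C4=[O+]CCO4)[C@H](Br)CC[C@](C)(O)[C@@H]23)CC[C@H]1Br | intermediate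
22 | spiro ortho ester of the target lactone with ethylene glycol (not isolated) | CC1(C)C[C@](O)(C[C@H]2CC[C@@]34C5(OCCO5)O[C@@](C)(CC[C@H]3Br)[C@@H]24)CC[C@H]1Br | intermediate
23 | target CNP0282702.1: bridged bromo γ-lactone carrying the [(1R,4R)-4-bromo-1-hydroxy-3,3-dimethylcyclohexyl]methyl group (side-chain CH R, quaternary ring-fusion C R, CHBr R, ring-fusion CH S, lactone C(CH3)O carbon S) | CC1(C)C[C@](O)(C[C@H]2CC[C@@]34C(=O)O[C@@](C)(CC[C@H]3Br)[C@@H]24)CC[C@H]1Br | target

**Totals**

Total step count: 16. Longest linear sequence: 12 steps (8 to 23, steps 5–16); the ring A branch (steps 1–4) joins at step 10.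

**Steps most likely to fail**

1. Step 16 (Proposed new method). What may go wrong: bromination on the face away from H-4a, followed by alkoxy or hydride shifts instead of the ring-bond shift; ionisation of the allylic ketal before bromination; bromoetherification by the C5 hydroxyl. Fallback with known chemistry, setting out from 19 and coming back at 23: Luche reduction of 19 (NaBH4, CeCl3·7H2O, MeOH, −40 °C, axial hydride delivery) should give the allylic alcohol F1. N-Bromosuccinimide in i-PrOH/CH2Cl2 at 0 °C (halonium-induced semipinacol rearrangement of an allylic alcohol, here with ring-contracting shift of C2) should give the hydroxy aldehyde F2, which closes at once to the bridged lactol F3. Oxidation of the lactol with TEMPO (cat.) and PhI(OAc)2 in CH2Cl2 then gives 23.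

2. Step 4. What may go wrong: loss of enantiopurity by bromonium transfer between alkenes, or capture of the bromonium ion by oxygen instead of the enol carbon. Fallback, setting out from 1 and coming back at 14: kinetic enolisation and acetylation of 1 (LiN(i-Pr)2, then Ac2O, THF, −78 °C) gives the achiral enol acetate F4. Bromonium-induced cyclisation with Et2SBr·SbBrCl5 in MeNO2 at −25 °C gives the racemic bromoketone F5. Used in step 10 with enantiopure 13, this gives 14 together with its diastereomer F6 (antipodal ring A), and the two are separated by chromatography.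

3. Step 11. What may go wrong: double addition of the Grignard reagent to the lactone, or translactonisation by the ring A alkoxide. Fallback, setting out from 14 and coming back at 15: aminolysis of the lactone with AlMe3 and MeNH(OMe)·HCl in CH2Cl2 (0 °C to rt) gives the hydroxy Weinreb amide F7. Excess [2-(1,3-dioxolan-2-yl)ethyl]MgBr in THF at 0 °C then gives 15, over-addition being blocked by the chelated tetrahedral intermediate.

**Further compounds**

F1 | step 16 | (1R,4R,4aS,5S)-4-{[(1R,4R)-4-bromo-1-hydroxy-3,3-dimethylcyclohexyl]methyl}-5-methyl-1,2,3,4,4a,5,6,7-octahydronaphthalene-1,5-diol | CC1(C)C[C@](O)(C[C@H]2CC[C@@H](O)C3=CCC[C@](C)(O)[C@@H]23)CC[C@H]1Br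
F2 | step 16 | ring-contracted bromo hydroxy aldehyde (open form of the lactol) | CC1(C)C[C@](O)(C[C@H]2CC[C@@]3(C=O)[C@H](Br)CC[C@](C)(O)[C@@H]23)CC[C@H]1Br
F3 | step 16 | bridged bromo lactol of the target skeleton (mixture at the lactol carbon) | CC1(C)C[C@](O)(C[C@H]2CC[C@@]34C(O)O[C@@](C)(CC[C@H]3Br)[C@@H]24)CC[C@H]1Br
F4 | step 4 | 6-methylhepta-1,5-dien-2-yl acetate | CC(=O)OC(=C)CCC=C(C)C
F5 | step 4 | racemic 4-bromo-3,3-dimethylcyclohexan-1-one | CC1(C)CC(=O)CCC1Br
F6 | step 4 | (1R,2R,5R)-2-{[(1S,4S)-4-bromo-1-hydroxy-3,3-dimethylcyclohexyl]methyl}-6-oxabicyclo[3.2.1]octan-7-one | CC1(C)C[C@@](O)(C[C@H]2CC[C@@H]3C[C@H]2C(=O)O3)CC[C@@H]1Br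
F7 | step 11 | (1R,2R,5R)-2-{[(1R,4R)-4-bromo-1-hydroxy-3,3-dimethylcyclohexyl]methyl}-5-hydroxy-N-methoxy-N-methylcyclohexane-1-carboxamide | CC1(C)C[C@](O)(C[C@H]2CC[C@@H](O)C[C@H]2C(=O)N(C)OC)CC[C@H]1Br
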